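**Retrosynthetic overview**
- Target ⇒ key C1'–O ester bond: attack of 3-methylbutanoic acid with inversion at the benzylic carbon of the trans-(1'S,2'R)-epoxy carbinol. This epoxide comes from asymmetric oxygen transfer to the E-alkene suberenol, and both C–O events run in one flask.
- Suberenol ⇒ Heck coupling of 6-bromo-7-methoxycoumarin with 2-methylbut-3-en-2-ol.
- 6-Bromo-7-methoxycoumarin ⇒ Wittig olefination/lactonisation of 5-bromo-2-hydroxy-4-methoxybenzaldehyde.
- Ring order: the benzene ring is bought; the pyran-2-one ring is the only permanent ring made (step 1); the oxirane is a transient ring made and opened in step 3.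

Assumption: 5-bromo-2-hydroxy-4-methoxybenzaldehyde is bought as a catalogue building block; BHA* in step 3 means the antipode of N,N'-dihydroxy-N,N'-bis(diphenylacetyl)-trans-cyclohexane-1,2-diamine that delivers oxygen to the Re,Re face of the alkene, fixed by one pilot run because the sense of induction of the new catalyst system cannot be predicted with certainty.

**Step 1**
Reactants: 1 5-bromo-2-hydroxy-4-methoxybenzaldehyde; 2 ethyl (triphenylphosphoranylidene)acetate
Product: 5 6-bromo-7-methoxy-2H-chromen-2-one, via (E)-cinnamate ester 3 (not isolated), via (Z)-cinnamate ester 4 (not isolated)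
Conditions: 2 (1.3 equiv), PhNEt2, reflux (ca. 215 °C), 4 h; 1 M HCl wash
Reagents that add atoms: ethyl (triphenylphosphoranylidene)acetate, CCOC(=O)C=P(c1ccccc1)(c1ccccc1)c1ccccc1
Why: Wittig olefination gives the cinnamates, and at this temperature the E-ester isomerises to the Z-ester, whose phenol closes the pyran-2-one ring by intramolecular transesterification with loss of ethanol; no stereocentre is formed.

**Step 2**
Reactants: 5 6-bromo-7-methoxy-2H-chromen-2-one; 6 2-methylbut-3-en-2-ol
Product: 7 suberenol, 6-[(E)-3-hydroxy-3-methylbut-1-en-1-yl]-7-methoxy-2H-chromen-2-one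
Conditions: 6 (2 equiv), Pd(OAc)2 (5 mol%), P(o-tol)3 (10 mol%), Et3N (2.5 equiv), DMF, 100 °C, 12 h
Reagents that add atoms: 2-methylbut-3-en-2-ol, C=CC(C)(C)O
Why: Mizoroki–Heck reaction: oxidative addition of the aryl bromide to zerovalent palladium, syn-carbopalladation at the terminal alkene carbon and syn-β-hydride elimination give the E-alkene only, the tertiary carbinol cannot isomerise to a ketone, and the electron-poor coumarin alkene does not compete.

**Step 3**
Reactants: 7 suberenol; 8 cumene hydroperoxide; 9 3-methylbutanoic acid
Product: 11 (1R,2R)-2,3-dihydroxy-1-(7-methoxy-2-oxo-2H-chromen-6-yl)-3-methylbutyl 3-methylbutanoate, via trans-epoxy carbinol 10 (not isolated)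
Conditions: Hf(OtBu)4 (10 mol%), BHA* (12 mol%), 8 (1.5 equiv), dry toluene, 0 °C, 24 h; then 9 (3 equiv), 0 → 40 °C; aq. Na2S2O3/NaHCO3 work-up
Reagents that add atoms: cumene hydroperoxide, CC(C)(OO)c1ccccc1; 3-methylbutanoic acid, CC(C)CC(=O)O
Why: Proposed new method: a one-flask catalytic asymmetric anti-hydroxy-acyloxylation in which the catalyst formed from Hf(OtBu)4 and BHA* (tetravalent hafnium) first binds the tertiary alkoxide of 7 and the alkyl peroxide and transfers oxygen to the Re,Re face of the E-alkene (sets C2' as R and gives the 1'S,2'R trans-epoxide 10). Once the peroxide is spent, the same metal centre holds 10 as a five-membered alkoxide–epoxide chelate that isovalerate opens at the distal benzylic carbon by SN2 attack with inversion (sets C1' as R and forms the key C1'–O ester bond); this carbon is favoured by the chelate geometry and the ortho-methoxy donor, while C2' is neopentyl-like and blocked. The closest known reaction types are the hydroxyl-directed group 4 metal/bishydroxamic acid epoxidation of tertiary allylic alcohols and the Ti(OiPr)4-mediated C3-selective opening of 2,3-epoxy alcohols by carboxylic acids, which have not been merged under one chiral catalyst nor shown on this substrate class.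

**Compound list**
1 | 5-bromo-2-hydroxy-4-methoxybenzaldehyde | COc1cc(O)c(C=O)cc1Br | starting material
2 | ethyl (triphenylphosphoranylidene)acetate | CCOC(=O)C=P(c1ccccc1)(c1ccccc1)c1ccccc1 | starting material
3 | ethyl (E)-3-(5-bromo-2-hydroxy-4-methoxyphenyl)prop-2-enoate | CCOC(=O)/C=C/c1cc(Br)c(OC)cc1O | intermediate
4 | ethyl (Z)-3-(5-bromo-2-hydroxy-4-methoxyphenyl)prop-2-enoate | CCOC(=O)/C=C\c1cc(Br)c(OC)cc1O | intermediate
5 | 6-bromo-7-methoxy-2H-chromen-2-one | COc1cc2oc(=O)ccc2cc1Br | intermediate
6 | 2-methylbut-3-en-2-ol | C=CC(C)(C)O | starting material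
7 | suberenol, 6-[(E)-3-hydroxy-3-methylbut-1-en-1-yl]-7-methoxy-2H-chromen-2-one | COc1cc2oc(=O)ccc2cc1/C=C/C(C)(C)O | intermediate
8 | cumene hydroperoxide (2-hydroperoxypropan-2-ylbenzene) | CC(C)(OO)c1ccccc1 | starting material
9 | 3-methylbutanoic acid (isovaleric acid) | CC(C)CC(=O)O | starting material
10 | 6-[(2S,3R)-3-(2-hydroxypropan-2-yl)oxiran-2-yl]-7-methoxy-2H-chromen-2-one | COc1cc2oc(=O)ccc2cc1[C@@H]1O[C@H]1C(C)(C)O | intermediate
11 | (1R,2R)-2,3-dihydroxy-1-(7-methoxy-2-oxo-2H-chromen-6-yl)-3-methylbutyl 3-methylbutanoate | COc1cc2oc(=O)ccc2cc1[C@@H](OC(=O)CC(C)C)[C@@H](O)C(C)(C)O | target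

**Total step count:** 3. **Longest linear sequence:** 3 steps (1 → 5 → 7 → 11).

**Steps most likely to fail, with fallbacks**

Step 3 (the proposed new one-flask reaction) is the riskiest. Facial control may be low or reversed, the acid may strip the ligand, the benzylic carbon may ionise (loss of inversion or rearrangement to a ketone), and the acyl group may shift to the neighbouring hydroxyl. The fallback uses known chemistry only, sets out from 7 and comes back to the route at 11. Alkene 7 is epoxidised without hydroxyl direction by Shi epoxidation with 1,2:4,5-di-O-isopropylidene-β-L-erythro-2,3-hexodiulo-2,6-pyranose (30 mol%), KHSO5 (as 2KHSO5·KHSO4·K2SO4), K2CO3 and Bu4NHSO4 in MeCN/dimethoxymethane/aqueous buffer (pH 10.5) at 0 °C. This ketone is the mirror image of the usual D-fructose-derived one, which gives the benzylic R epoxide of trans-β-substituted styrenes, so the L-ketone gives the 1'S,2'R epoxide 10, now isolated. Epoxide 10 is then opened at the benzylic carbon with inversion by Ti(OiPr)4 (1.5 equiv) and 9 (2 equiv) in CH2Cl2 at 0 °C → rt, giving 11. No compound outside the list is made on this way: none (F0).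

Step 2 may suffer from slow oxidative addition to the ortho-methoxy aryl bromide, palladium black, or dehydration of the tertiary allylic alcohol to a diene at 100 °C. The fallback sets out from 5 and comes back at 7, and replaces carbopalladation by a Suzuki–Miyaura coupling in which the E-geometry is fixed beforehand. 2-Methylbut-3-yn-2-ol is converted by CuCl/Xantphos/NaOtBu-catalysed syn-protoboration with B2pin2 and MeOH into (E)-2-methyl-4-(4,4,5,5-tetramethyl-1,3,2-dioxaborolan-2-yl)but-3-en-2-ol F2. F2 is coupled with 5 using Pd(dppf)Cl2 (3 mol%) and K2CO3 in dioxane/water at 80 °C, with a mildly acidic work-up to re-close any opened lactone, giving 7.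

Step 1 may give tar or stall at the E-ester under the 215 °C conditions. The fallback sets out from 1 and comes back at 5, and builds the lactone by Knoevenagel condensation instead of olefination. Aldehyde 1 and Meldrum's acid (2,2-dimethyl-1,3-dioxane-4,6-dione) with catalytic piperidinium acetate in EtOH at reflux give 6-bromo-7-methoxy-2-oxo-2H-chromene-3-carboxylic acid F1. F1 is protodecarboxylated with Ag2CO3 (10 mol%) and AcOH in DMSO at 120 °C (or Cu powder in quinoline at 200 °C) to 5.

**Further compounds**
F1 | step 1 | 6-bromo-7-methoxy-2-oxo-2H-chromene-3-carboxylic acid | COc1cc2oc(=O)c(C(=O)O)cc2cc1Br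
F2 | step 2 | (E)-2-methyl-4-(4,4,5,5-tetramethyl-1,3,2-dioxaborolan-2-yl)but-3-en-2-ol | CC(C)(O)/C=C/B1OC(C)(C)C(C)(C)O1
F0 | step 3 | none | none
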